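**Remarks on the chemistry (made before the route)**

- Structure check: C3 is S in the target. The C3 boronate with the same spatial arrangement is also S, because boron ranks below both carbon neighbours and oxygen above them. A stereoretentive C–B to C–O oxidation is therefore what the route needs.
- Chiral acid: the sense of induction cannot be predicted, and a calibration run would settle which enantiomer delivers the (3S) boronate.

## Structural features

Asperimide C is a 2,2-dimethylchroman-3-ol (benzene ring A fused to dihydropyran ring B) joined through a CH2 group at C7 to C3 of a 1H-pyrrole-2,5-dione (ring C), whose C4 carries a 4-hydroxyphenyl group (ring D). The only stereocentre is C3 of ring B, (S), a secondary carbinol between the quaternary, oxygen-bearing C2 and the benzylic C4. It has no stereogenic neighbour, so the task is absolute control with no relay. The fragile parts are the N-unsubstituted maleimide (acidic N–H, electrophilic toward hydroxide and soft nucleophiles) and the CH2 link, which is both benzylic and allylic to ring C and can let the alkene migrate to the exocyclic position under base. The phenol is oxidisable, and the tertiary aryl ether C2–O1 next to a carbinol can ionise in strong acid. The real difficulty is twofold: an isolated carbinol stereocentre beside a quaternary carbon, and the union of two halves through an sp3 carbon in the presence of three acidic protons. The key step exploits the fact that C4, C3 and C2 bridge C4a and O1. Ring B is therefore an ortho-quinone methide (C4=C4a–C8a=O1) plus a two-carbon alkene whose C2 end carries the gem-dimethyl group and whose C3 end carries boron as a masked hydroxyl. C7 lies para to C4a, so a bromine placed there stays clear of the cycloaddition and serves later as the coupling handle.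

## Logic of the disconnections

**12 to 8 and 11.** The bond between the CH2 link and C3 of ring C is cut. This separates the chiral bicycle from the achiral heteroaryl half at the latest point and needs no protecting group. The forward step must be an sp3–sp2 coupling in which the benzylic boron of 8 transfers faster than it is protonated, and in which the bromide of 11 still undergoes oxidative addition although the imide and phenol are deprotonated. The opposite polarity (aryl boron on ring A, bromomethyl group on ring C) was set aside. It needs a radical bromination, a phenol protecting group and an allylic bromide next to an acidic imide N–H that would alkylate itself under base. An aldol-type construction of ring C from a simple alkanamide was also set aside, because such α-protons are too weakly acidic.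

**11 to 9 and 10.** The aryl–C4 bond of ring C is cut, which reduces the heteroaryl half to two commercial compounds. The forward step must stop after one arylation of a symmetrical dibromide.

**8 to 6 and 7.** The C7–CH2 bond is cut. The one-carbon link and its boron arrive together, and the aryl bromide is used directly. The forward step must couple only one boron of 7 and must not consume 8 in a second coupling.

**6 to 5.** The C3–O bond is traced back to a C3–B bond. This turns the carbinol into the product of a carbon–carbon bond-forming event. The forward oxidation must proceed with retention and faster than β-elimination of the C2 aryloxide.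

**5 to 2 and 3, through 4.** The bonds C4–C3 and O1–C2 are cut, which opens ring B into the quinone methide 4 and the alkene 3. Ring B, the gem-dimethyl group, the C3 heteroatom handle and the stereocentre all appear in one step from two simple pieces. The forward step must be regioselective (boron on C3), must keep boron in the product and must select one alkene face.

**2 to 1.** The benzylic alcohol is traced to the aldehyde, a one-step reduction of a commercial compound.

## Other disconnections considered

**Alternative 1:** The cut takes ring C apart completely: the two bonds from its alkene carbons to the carbonyl carbons and one carbonyl–nitrogen bond. This leaves the internal alkyne A1, benzyl isocyanate A2 and gaseous carbonyl units. In the forward direction Ru3(CO)12 would join them under carbonylation pressure at about 130–160 °C to the fully substituted imide A3.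
- In its favour: the reaction type is established and the whole heterocycle with both carbon substituents forms in one operation. The orientation of the alkyne is irrelevant, because both alkyne carbons end as carbonyl-bearing carbons.
- Against it here: the cut does not address the C3 carbinol, which must be set by another asymmetric step on the way to A1. The nitrogen arrives benzylated, and an N-benzyl imide is hard to unmask without damaging ring C, so a detour through the anhydride would be needed. Both hydroxyls must travel as silyl ethers. The propargylic, benzylic CH2 of A1 may isomerise to an allene at the required temperature.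
- Comparison: on mechanism the alternative is the better, since its key step is known and step 2 of the chosen plan is not. On structure it is weaker, because it spends the key step on an achiral ring that the chosen plan buys as 9. On step economy it is weaker, since protection, alkyne assembly, imide unmasking and desilylation take it well beyond six steps.

**Alternative 2:** The cut removes C8a–O1, C4a–C4 and O1–C2, so ring B is traced to the aryne precursor A4 and 3-methylbut-2-enal A5. In the forward direction fluoride releases a 3-chloroaryne from A4 and the enal carbonyl adds across it to a benzoxete. This opens to an ortho-quinone methide, and an oxa-6π electrocyclisation closes the 2H-chromene A6. The chlorine steers the oxygen to the remote aryne carbon.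
- In its favour: three bonds and ring B form in one known step, and the gem-dimethyl group comes from a cheap enal. The C3=C4 alkene of A6 belongs to the substrate class for which asymmetric epoxidation with chiral manganese salen complexes is most dependable, so absolute control at C3 would rest on proven ground. On that point the alternative is the better.
- Against it here: the key step sets no stereocentre, and the derived epoxide then needs a regioselective benzylic reduction. The chlorine is only a regiochemical auxiliary and must be removed. A4 itself needs several steps, and the protected hydroxymethyl group still has to become a coupling handle.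
- Comparison: on structure the two plans are equal in ring-forming power, since both reach ring B through an ortho-quinone methide, but the chosen plan installs the C3 handle and the stereocentre in the same event. On mechanism the alternative is the safer. On step economy it is clearly longer.

**Alternative 3:** The cut is the single bond O1–C8a, which leads to the bromo alcohol A7. In the forward direction Pd(OAc)2 with 2-(di-tert-butylphosphino)-1,1'-binaphthyl and Cs2CO3 would arylate the tertiary alkoxide intramolecularly to the chromane ester A8.
- In its favour: the reaction is known for tertiary alcohols, whose alkoxide carbon has no hydrogen for β-hydride loss. The ring size is unambiguous. The stereocentre would come from an osmium-catalysed asymmetric dihydroxylation of a prenyl arene, a trisubstituted alkene class with predictable face selectivity. On stereochemical reliability the alternative is the better.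
- Against it here: C–O reductive elimination from a hindered tertiary alkoxide is slow and competes with hydrodebromination. The secondary hydroxyl must be protected and later released. C7 arrives as an ester, so reduction and activation are needed before any coupling.
- Comparison: on structure the alternative forms one bond where the chosen plan forms two bonds and a stereocentre. On mechanism it is the better. On step economy it is roughly twice as long.

Key step: step 2

## Route

Step 1
Reactants: 1 4-bromo-2-hydroxybenzaldehyde
Product: 2 5-bromo-2-(hydroxymethyl)phenol
Conditions: NaBH4 (1 equiv), MeOH, 0 °C; aq. NH4Cl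
Reagents that add atoms: none
Why: Borohydride reduction of the aryl aldehyde; the aryl bromide is inert, the phenol only consumes some hydride as its phenoxide, and the mildly acidic work-up avoids premature ionisation of the salicyl alcohol.

Step 2
Reactants: 2 5-bromo-2-(hydroxymethyl)phenol; 3 2-methylprop-1-enylboronic acid pinacol ester
Product: 5 (3S)-7-bromo-2,2-dimethyl-3-(4,4,5,5-tetramethyl-1,3,2-dioxaborolan-2-yl)chromane, via bromo ortho-quinone methide 4 (not isolated)
Conditions: 3,3'-bis(2,4,6-triisopropylphenyl)-1,1'-binaphthyl-2,2'-diyl N-(trifluoromethanesulfonyl)phosphoramide (10 mol %, enantiomer chosen for the (3S) boronate), 3 (3 equiv), 5 Å molecular sieves, CH2Cl2, −20 °C to rt, 2 added slowly as a dilute solution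
Reagents that add atoms: none
Why: Proposed new method: the chiral acid protonates the benzylic hydroxyl of 2 and expels water to give 4, which stays hydrogen-bonded or ion-paired to the phosphoramide anion, and the boron-bearing CH of 3 bonds to the exocyclic CH2 while positive charge builds on the CMe2 carbon before the phenolic oxygen closes onto it, the closest known reaction type being the chiral Brønsted acid catalysed inverse-electron-demand oxa-Diels–Alder reaction of ortho-quinone methides formed in the flask with styrenes and enol ethers. Ring B is closed by this concerted, asynchronous (4+2) cycloaddition, which forms C4–C3 and O1–C2 and is driven by rearomatisation of ring A (in the stepwise limit, six-membered capture of the tertiary cation by the phenol oxygen). The C3 stereocentre is set by catalyst control. Because the methide terminus is CH2, shielding one face of 4 is not enough, and the chiral pocket must also fix the orientation of the alkene (pinacolboryl group turned away from the 3,3'-aryl wall) so that a single enantiotopic face of the C=C bond is presented. Regioselectivity is secured by the substrate: the cation is tertiary and hyperconjugatively stabilised by the adjacent C–B bond, and the less hindered CH terminus is the one that attacks. The acid is chosen stronger than the parent phosphoric acid because 2 is a primary, bromo-substituted benzylic alcohol that ionises reluctantly and 3 is only a moderate nucleophile. Slow addition of 2 into excess 3 keeps 4 from condensing with itself. The pinacol ester is used and not the free boronic acid, so that boron cannot exchange onto the two hydroxyls of 2 and divert the reaction into alkenyl transfer with loss of boron.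

Step 3
Reactants: 5 (3S)-7-bromo-2,2-dimethyl-3-(4,4,5,5-tetramethyl-1,3,2-dioxaborolan-2-yl)chromane
Product: 6 (3S)-7-bromo-2,2-dimethylchroman-3-ol
Conditions: NaBO3·4H2O (3 equiv), THF/H2O (1:1), 0 °C to rt
Reagents that add atoms: sodium perborate tetrahydrate, [Na+].[O-]OB=O.O.O.O.O
Why: Oxidation of a secondary alkylboronic ester: the peroxide ate complex undergoes 1,2-migration of C3 from boron to oxygen with retention, so (3S)-5 should give (3S)-6. Perborate is the mildest common oxidant, chosen so that migration outruns anti-periplanar loss of the C2 aryloxide, and the aryl bromide is untouched.

Step 4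
Reactants: 6 (3S)-7-bromo-2,2-dimethylchroman-3-ol; 7 bis(4,4,5,5-tetramethyl-1,3,2-dioxaborolan-2-yl)methane
Product: 8 (3S)-2,2-dimethyl-7-[(4,4,5,5-tetramethyl-1,3,2-dioxaborolan-2-yl)methyl]chroman-3-ol
Conditions: Pd[P(t-Bu)3]2 (5 mol %), 7 (1.5 equiv), aq. KOH (8 M, 2 equiv), 1,4-dioxane, rt
Reagents that add atoms: none
Why: Suzuki–Miyaura mono-coupling of a gem-diborylmethane with an aryl bromide: hydroxide turns one boron of 7 into a borate whose transfer to arylpalladium is accelerated by the second boron on the same carbon, so 7 should react much faster than the benzylic boronate 8 that forms. The free secondary alcohol and the stereocentre are not involved.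

Step 5
Reactants: 9 3,4-dibromo-1H-pyrrole-2,5-dione; 10 4-hydroxyphenylboronic acid
Product: 11 3-bromo-4-(4-hydroxyphenyl)-1H-pyrrole-2,5-dione
Conditions: PdCl2(dppf) (5 mol %; dppf = 1,1'-bis(diphenylphosphino)ferrocene), 9 (1.5 equiv), aq. NaHCO3 (3 equiv), 1,2-dimethoxyethane, 60 °C; dilute HCl on work-up
Reagents that add atoms: none
Why: Suzuki–Miyaura mono-arylation of a dibromomaleimide: the first aryl group is a para-hydroxyphenyl donor conjugated to the remaining C–Br carbon and deactivates it toward a second oxidative addition, and the excess of 9 reinforces this. Bicarbonate activates the boronic acid while the phenol stays largely un-ionised, which limits addition–elimination of oxygen nucleophiles at the C–Br bonds.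

Step 6
Reactants: 8 (3S)-2,2-dimethyl-7-[(4,4,5,5-tetramethyl-1,3,2-dioxaborolan-2-yl)methyl]chroman-3-ol; 11 3-bromo-4-(4-hydroxyphenyl)-1H-pyrrole-2,5-dione
Product: 12 Asperimide C
Conditions: Pd(OAc)2 (5 mol %), 2-dicyclohexylphosphino-2',6'-dimethoxybiphenyl (10 mol %), K3PO4 (4 equiv), 1,4-dioxane/H2O (5:1), degassed, 90 °C; aq. NH4Cl to pH 5
Reagents that add atoms: none
Why: B-benzyl Suzuki–Miyaura coupling (sp3–sp2) of a primary benzylic boronate with an alkenyl bromide; the electron-rich biaryl phosphine on zerovalent palladium supports oxidative addition although 11 is present as its imidate and phenoxide, and a benzylpalladium has no β-hydrogen to lose. The deprotonated imide is protected from hydroxide attack and from base-induced migration of the ring C alkene; no stereocentre is touched, and acidification releases 12.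

## Compound list

1 | 4-bromo-2-hydroxybenzaldehyde | O=Cc1ccc(Br)cc1O | starting material
2 | 5-bromo-2-(hydroxymethyl)phenol | OCc1ccc(Br)cc1O | intermediate
3 | 2-methylprop-1-enylboronic acid pinacol ester | CC(C)=CB1OC(C)(C)C(C)(C)O1 | starting material
4 | 3-bromo-6-methylidenecyclohexa-2,4-dien-1-one (formed in the flask) | C=C1C=CC(Br)=CC1=O | intermediate
5 | (3S)-7-bromo-2,2-dimethyl-3-(4,4,5,5-tetramethyl-1,3,2-dioxaborolan-2-yl)chromane | CC1(C)Oc2cc(Br)ccc2C[C@@H]1B1OC(C)(C)C(C)(C)O1 | intermediate
6 | (3S)-7-bromo-2,2-dimethylchroman-3-ol | CC1(C)Oc2cc(Br)ccc2C[C@@H]1O | intermediate
7 | bis(4,4,5,5-tetramethyl-1,3,2-dioxaborolan-2-yl)methane | CC1(C)OB(CB2OC(C)(C)C(C)(C)O2)OC1(C)C | starting material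
8 | (3S)-2,2-dimethyl-7-[(4,4,5,5-tetramethyl-1,3,2-dioxaborolan-2-yl)methyl]chroman-3-ol | CC1(C)Oc2cc(CB3OC(C)(C)C(C)(C)O3)ccc2C[C@@H]1O | intermediate
9 | 3,4-dibromo-1H-pyrrole-2,5-dione | O=C1NC(=O)C(Br)=C1Br | starting material
10 | 4-hydroxyphenylboronic acid | OB(O)c1ccc(O)cc1 | starting material
11 | 3-bromo-4-(4-hydroxyphenyl)-1H-pyrrole-2,5-dione | O=C1NC(=O)C(c2ccc(O)cc2)=C1Br | intermediate
12 | Asperimide C, 3-(4-hydroxyphenyl)-4-{[(3S)-3-hydroxy-2,2-dimethylchroman-7-yl]methyl}-1H-pyrrole-2,5-dione | CC1(C)Oc2cc(CC3=C(c4ccc(O)cc4)C(=O)NC3=O)ccc2C[C@@H]1O | target

## Step count and least certain steps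

Total step count: 6. Longest linear sequence: 5 (steps 1, 2, 3, 4 and 6). Step 5 is a one-step branch.

**Step 2 (key step).**
- Most likely failure: poor enantioface selection. The alkene has no group the catalyst can hold, and with a CH2 methide terminus the outcome depends on the mutual orientation of both partners.
- Further risks: loss of boron from the developing β-boryl cation (net prenylation of the phenol), acid-induced protodeboronation of 3, and self-condensation of 4.
- Fallback by known chemistry, from 1 back to 6: addition of 2-methylprop-1-enylmagnesium bromide (2.5 equiv, THF, 0 °C) to 1 should give racemic 5-bromo-2-(1-hydroxy-3-methylbut-2-en-1-yl)phenol F1. Acid-catalysed cyclodehydration (catalytic TsOH, toluene, 60 °C) should give 7-bromo-2,2-dimethyl-2H-chromene F2. Jacobsen epoxidation follows, with (S,S)-[N,N'-bis(3,5-di-tert-butylsalicylidene)-1,2-cyclohexanediaminato]manganese chloride (a trivalent manganese complex), NaOCl and 4-phenylpyridine N-oxide in CH2Cl2 at 0 °C. This enantiomer of the catalyst is the one expected for this substrate class to give (3S,4S)-7-bromo-3,4-epoxy-2,2-dimethylchromane F3. Hydride opening at the benzylic C4 (LiAlH4, THF, 0 °C) keeps the C3–O bond and returns to the route at 6.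

**Step 6.**
- Most likely failure: slow oxidative addition into the deprotonated, push–pull bromide of 11, so that protodeboronation of 8 or slow decomposition in hot aqueous base takes over.
- Fallback that reverses the order of bond formation, from 8 back to 12: 8 is coupled first with a threefold excess of the far more electrophilic 9 (Pd(OAc)2, 2-dicyclohexylphosphino-2',6'-dimethoxybiphenyl, K3PO4, toluene/H2O, 60 °C). This should give 3-bromo-4-{[(3S)-3-hydroxy-2,2-dimethylchroman-7-yl]methyl}-1H-pyrrole-2,5-dione F4. The easily transferred aryl group of 10 is then introduced (PdCl2(dppf), aq. NaHCO3, 1,2-dimethoxyethane, 70 °C), which returns to the route at 12.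

**Step 5.**
- Most likely failure: over-arylation, or displacement of bromide from 9 by oxygen nucleophiles through addition–elimination. Binding of the imidate to palladium may also slow the catalyst.
- Fallback with a protected nitrogen, from 10 back to 12: 10 is coupled with commercial 3,4-dibromo-1-methylpyrrole-2,5-dione under the conditions of step 5 to give 3-bromo-4-(4-hydroxyphenyl)-1-methylpyrrole-2,5-dione F5. Coupling with 8 under the conditions of step 6 gives N-methyl Asperimide C F6. Aqueous KOH in ethanol at reflux, then HCl, gives the anhydride 3-(4-hydroxyphenyl)-4-{[(3S)-3-hydroxy-2,2-dimethylchroman-7-yl]methyl}furan-2,5-dione F7. Hexamethyldisilazane and MeOH in DMF at rt convert F7 into 12.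

**Step 4.**
- Most likely failure: a second coupling of 8 with 6 to a diarylmethane, or protodeboronation of the benzylic boronate in aqueous KOH.
- Fallback by homologation, from 6 back to 8: Miyaura borylation of 6 (bis(pinacolato)diboron, PdCl2(dppf), KOAc, 1,4-dioxane, 80 °C) gives (3S)-2,2-dimethyl-7-(4,4,5,5-tetramethyl-1,3,2-dioxaborolan-2-yl)chroman-3-ol F8. Matteson one-carbon homologation (BrCH2Cl and n-BuLi in excess, THF, −78 °C to rt) inserts the CH2 group and returns to the route at 8.

## Further compounds

F1 | step 2 | 5-bromo-2-(1-hydroxy-3-methylbut-2-en-1-yl)phenol (racemic) | CC(C)=CC(O)c1ccc(Br)cc1O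
F2 | step 2 | 7-bromo-2,2-dimethyl-2H-chromene | CC1(C)C=Cc2ccc(Br)cc2O1
F3 | step 2 | (3S,4S)-7-bromo-3,4-epoxy-2,2-dimethylchromane | CC1(C)Oc2cc(Br)ccc2[C@@H]2O[C@H]12
F4 | step 6 | 3-bromo-4-{[(3S)-3-hydroxy-2,2-dimethylchroman-7-yl]methyl}-1H-pyrrole-2,5-dione | CC1(C)Oc2cc(CC3=C(Br)C(=O)NC3=O)ccc2C[C@@H]1O
F5 | step 5 | 3-bromo-4-(4-hydroxyphenyl)-1-methylpyrrole-2,5-dione | CN1C(=O)C(Br)=C(c2ccc(O)cc2)C1=O
F6 | step 5 | N-methyl Asperimide C | CC1(C)Oc2cc(CC3=C(c4ccc(O)cc4)C(=O)N(C)C3=O)ccc2C[C@@H]1O
F7 | step 5 | 3-(4-hydroxyphenyl)-4-{[(3S)-3-hydroxy-2,2-dimethylchroman-7-yl]methyl}furan-2,5-dione | CC1(C)Oc2cc(CC3=C(c4ccc(O)cc4)C(=O)OC3=O)ccc2C[C@@H]1O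
F8 | step 4 | (3S)-2,2-dimethyl-7-(4,4,5,5-tetramethyl-1,3,2-dioxaborolan-2-yl)chroman-3-ol | CC1(C)Oc2cc(B3OC(C)(C)C(C)(C)O3)ccc2C[C@@H]1O
A1 | alternative 1 | (3S)-3-(tert-butyldimethylsilyloxy)-7-{3-[4-(tert-butyldimethylsilyloxy)phenyl]prop-2-yn-1-yl}-2,2-dimethylchromane | CC1(C)Oc2cc(CC#Cc3ccc(O[Si](C)(C)C(C)(C)C)cc3)ccc2C[C@@H]1O[Si](C)(C)C(C)(C)C
A2 | alternative 1 | benzyl isocyanate | O=C=NCc1ccccc1
A3 | alternative 1 | N-benzyl bis(tert-butyldimethylsilyl) Asperimide C | CC1(C)Oc2cc(CC3=C(c4ccc(O[Si](C)(C)C(C)(C)C)cc4)C(=O)N(Cc4ccccc4)C3=O)ccc2C[C@@H]1O[Si](C)(C)C(C)(C)C
A4 | alternative 2 | 3-chloro-5-[(methoxymethoxy)methyl]-2-(trimethylsilyl)phenyl trifluoromethanesulfonate | COCOCc1cc(Cl)c([Si](C)(C)C)c(OS(=O)(=O)C(F)(F)F)c1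
A5 | alternative 2 | 3-methylbut-2-enal | CC(C)=CC=O
A6 | alternative 2 | 5-chloro-7-[(methoxymethoxy)methyl]-2,2-dimethyl-2H-chromene | CC1(C)Oc2cc(COCOC)cc(Cl)c2C=C1
A7 | alternative 3 | methyl 3-bromo-4-[(2S)-3-hydroxy-2-(methoxymethoxy)-3-methylbutyl]benzoate | COC(=O)c1ccc(C[C@H](OCOC)C(C)(C)O)c(Br)c1
A8 | alternative 3 | methyl (3S)-3-(methoxymethoxy)-2,2-dimethylchromane-7-carboxylate | COC(=O)c1ccc2c(c1)OC(C)(C)[C@@H](OCOC)C2
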